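**Retrosynthetic overview**

1. Labels: C1 = C(OH)(C7H2O–), C2 = C=O, C3=C4, C5 = CHOBz, C6 = CHOH. The strategy rests on two features: C3=C4 is the only alkene of the ring C1–C6 and is conjugated to the C2 ketone, and the neighbouring C5/C6 trans (threo) diol has the configuration of C2/C3 of D-tartaric acid.
2. Zeylenone 23 ⇐ site-selective C5–O benzoylation of triol 22 ⇐ acetonide removal and PMB-to-benzoyl exchange at C7–O on enone 18.
3. 18 ⇐ ring-closing metathesis forming C3=C4 from dienone 17 (C2 vinyl ketone + C5 vinyl). This closes the six-membered carbocycle, the second and last ring made; the dioxolane on C5/C6 is made first, in step 1.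
4. 17 ⇐ C1–C2 bond by Felkin–Anh addition of lithiated methoxyallene (acryloyl anion equivalent) to the C1 ketone 13, with C6 controlling C1; 13 ⇐ C1–C7 bond from Weinreb amide 7 and PMBOCH2Li.
5. 7 ⇐ diethyl D-tartrate 1: its carbinol carbons are C5 and C6, its carboxyl carbons become C4 (CO2H → CH2OH → CHO → vinyl) and C1.

Key step: step 11

Assumption: the threo C5/C6 diol can only be bridged as a trans-dioxolane, so a trans-fused acetonide is carried through the ring closure; tributyl(iodomethyl)stannane and methoxyallene are taken as purchasable.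

**Route**

Step 1
Reactants: 1 diethyl D-tartrate
Product: 2 diethyl (4S,5S)-2,2-dimethyl-1,3-dioxolane-4,5-dicarboxylate
Conditions: Me2C(OMe)2, TsOH·H2O (cat.), cyclohexane, reflux, MeOH distilled off
Reagents that add atoms: 2,2-dimethoxypropane, COC(C)(C)OC
Why: Acid-catalysed transketalisation of the 1,2-diol gives the trans-dioxolane without touching the two tartrate stereocentres (future C5 and C6).

Step 2
Reactants: 2 diethyl (4S,5S)-2,2-dimethyl-1,3-dioxolane-4,5-dicarboxylate
Product: 3 (4S,5S)-5-(ethoxycarbonyl)-2,2-dimethyl-1,3-dioxolane-4-carboxylic acid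
Conditions: KOH (1.0 equiv), EtOH, 0 °C → rt; then 1 M HCl to pH 3, 0 °C
Reagents that add atoms: potassium hydroxide, [K+].[OH-]
Why: Monosaponification of a C2-symmetric diester, in which the first carboxylate slows hydrolysis of the second ester and either ester gives the same monoacid; the trans-dioxolane is the stable epimer, so base does not scramble it.

Step 3
Reactants: 3 (4S,5S)-5-(ethoxycarbonyl)-2,2-dimethyl-1,3-dioxolane-4-carboxylic acid
Product: 4 ethyl (4S,5R)-5-(hydroxymethyl)-2,2-dimethyl-1,3-dioxolane-4-carboxylate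
Conditions: BH3·SMe2, THF, 0 °C → rt; MeOH, then aqueous work-up
Reagents that add atoms: none
Why: Chemoselective borane reduction of a carboxylic acid (through the acyloxyborane) in the presence of an ester.

Step 4
Reactants: 4 ethyl (4S,5R)-5-(hydroxymethyl)-2,2-dimethyl-1,3-dioxolane-4-carboxylate
Product: 5 ethyl (4S,5S)-5-formyl-2,2-dimethyl-1,3-dioxolane-4-carboxylate
Conditions: Dess–Martin periodinane, CH2Cl2, 0 °C → rt; used crude
Reagents that add atoms: none
Why: Dess–Martin oxidation of the primary alcohol to the aldehyde under non-basic conditions, the trans-disubstituted dioxolane aldehyde being the thermodynamically preferred epimer.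

Step 5
Reactants: 5 ethyl (4S,5S)-5-formyl-2,2-dimethyl-1,3-dioxolane-4-carboxylate
Product: 6 ethyl (4S,5R)-5-ethenyl-2,2-dimethyl-1,3-dioxolane-4-carboxylate
Conditions: Ph3PCH3Br, KHMDS, THF, −78 → 0 °C
Reagents that add atoms: methyltriphenylphosphonium bromide, C[P+](c1ccccc1)(c1ccccc1)c1ccccc1.[Br-]
Why: Wittig methylenation, the unstabilised ylide reacting with the aldehyde far faster than with the ester, installs the C5 vinyl group (C4 plus the CH2 later lost as ethylene).

Step 6
Reactants: 6 ethyl (4S,5R)-5-ethenyl-2,2-dimethyl-1,3-dioxolane-4-carboxylate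
Product: 7 (4S,5R)-5-ethenyl-N-methoxy-N,2,2-trimethyl-1,3-dioxolane-4-carboxamide
Conditions: MeNH(OMe)·HCl, i-PrMgCl, THF, −20 → 0 °C; aq. NH4Cl
Reagents that add atoms: N,O-dimethylhydroxylamine hydrochloride, CNOC.Cl
Why: Direct aminolysis of the ester by the chloromagnesium amide of N,O-dimethylhydroxylamine gives the Weinreb amide without a free-acid stage.

Step 7
Reactants: 8 4-methoxybenzyl alcohol; 9 tributyl(iodomethyl)stannane
Product: 11 tributyl{[(4-methoxybenzyl)oxy]methyl}stannane, via sodium 4-methoxybenzyl oxide 10 (not isolated)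
Conditions: NaH, THF–DMF, 0 °C; then 9, rt
Reagents that add atoms: none
Why: Williamson etherification of the sodium alkoxide with the primary α-stannyl iodide gives the α-alkoxymethylstannane.

Step 8
Reactants: 7 (4S,5R)-5-ethenyl-N-methoxy-N,2,2-trimethyl-1,3-dioxolane-4-carboxamide; 11 tributyl{[(4-methoxybenzyl)oxy]methyl}stannane
Product: 13 1-[(4S,5R)-5-ethenyl-2,2-dimethyl-1,3-dioxolan-4-yl]-2-[(4-methoxybenzyl)oxy]ethan-1-one, via [(4-methoxybenzyl)oxy]methyllithium 12 (not isolated)
Conditions: 11, n-BuLi, THF, −78 °C; then 7, −78 °C; aq. NH4Cl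
Reagents that add atoms: none
Why: Tin–lithium exchange gives the α-alkoxymethyllithium, which acylates once on the Weinreb amide through the stable chelated tetrahedral intermediate and so gives the C1 ketone carrying C7.

Step 9
Reactants: 13 1-[(4S,5R)-5-ethenyl-2,2-dimethyl-1,3-dioxolan-4-yl]-2-[(4-methoxybenzyl)oxy]ethan-1-one; 14 methoxyallene
Product: 16 (2S)-2-[(4S,5R)-5-ethenyl-2,2-dimethyl-1,3-dioxolan-4-yl]-3-methoxy-1-[(4-methoxybenzyl)oxy]penta-3,4-dien-2-ol, via 1-lithio-1-methoxyallene 15 (not isolated)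
Conditions: 14, n-BuLi, THF, −40 °C; then 13, −78 °C; H2O quench
Reagents that add atoms: none
Why: 1,2-Addition of the acryloyl anion equivalent to the ketone, in which C6 sets the new C1 centre under polar Felkin–Anh control (C6–O anti to the incoming carbanion, which passes C6–H and not C5; the Cornforth arrangement predicts the same face), so that C1 should be (S) with C1–OH placed for the later cis C1/C6 diol.

Step 10
Reactants: 16 (2S)-2-[(4S,5R)-5-ethenyl-2,2-dimethyl-1,3-dioxolan-4-yl]-3-methoxy-1-[(4-methoxybenzyl)oxy]penta-3,4-dien-2-ol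
Product: 17 (4S)-4-[(4S,5R)-5-ethenyl-2,2-dimethyl-1,3-dioxolan-4-yl]-4-hydroxy-5-[(4-methoxybenzyl)oxy]pent-1-en-3-one
Conditions: 5% aq. H2SO4, THF, 0 °C, short contact; NaHCO3
Reagents that add atoms: water, O
Why: Enol ether hydrolysis of the 1-methoxyallene (protonation at the central allene carbon, addition of water, loss of methanol) unmasks the vinyl ketone much faster than cold dilute acid attacks the acetonide or the PMB ether.

Step 11
Reactants: 17 (4S)-4-[(4S,5R)-5-ethenyl-2,2-dimethyl-1,3-dioxolan-4-yl]-4-hydroxy-5-[(4-methoxybenzyl)oxy]pent-1-en-3-one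
Product: 18 (3aS,4S,7aR)-4-hydroxy-4-{[(4-methoxybenzyl)oxy]methyl}-2,2-dimethyl-3a,7a-dihydro-1,3-benzodioxol-5(4H)-one (C3=C4 enone, acetonide trans-fused on C5/C6)
Conditions: Grubbs II (5–10 mol%), CH2Cl2 (0.005 M), 40 °C, argon sparge
Reagents that add atoms: none
Why: Ring-closing olefin metathesis of an octa-1,7-diene: the ruthenium benzylidene first exchanges with the unhindered, more electron-rich C5 vinyl group, the C4 alkylidene so formed adds [2+2] across the C2 vinyl ketone, and cycloreversion of the ruthenacyclobutane gives the C3=C4 enone while the two terminal CH2 groups leave as ethylene. The closest known reaction type is the NHC–ruthenium RCM of tartrate- and sugar-derived dienes and vinyl-ketone dienes to conduritol- and gabosine-type cyclohexenes and cyclohexenones. One ring is closed, the six-membered carbocycle C1–C6, by RCM between C3 and C4 onto the existing dioxolane (trans ring fusion at C5–C6). No stereocentre is formed; C1, C5 and C6 are spectators, C1 having no α-hydrogen and C5 remaining an allylic ether. The step needs initiation at the C5 vinyl group and not at the enone, and ring closure in preference to cross-metathesis: the fully substituted C1 shields the vinyl ketone from intermolecular attack, the quaternary centre and the dioxolane hold the two alkenes gauche, and high dilution with loss of ethylene makes closure irreversible. The free tertiary C1–OH and the PMB ether are tolerated by the catalyst.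

Step 12
Reactants: 18 (3aS,4S,7aR)-4-hydroxy-4-{[(4-methoxybenzyl)oxy]methyl}-2,2-dimethyl-3a,7a-dihydro-1,3-benzodioxol-5(4H)-one
Product: 19 (3aS,4S,7aR)-4-hydroxy-4-(hydroxymethyl)-2,2-dimethyl-3a,7a-dihydro-1,3-benzodioxol-5(4H)-one
Conditions: DDQ, CH2Cl2–pH 7 buffer (10:1), 0 °C → rt
Reagents that add atoms: none
Why: Oxidative PMB cleavage by DDQ (benzylic hydride abstraction, then hydrolysis of the oxocarbenium ion) in wet solvent, so that water and not the neighbouring C1–OH traps the cation; enone and acetonide are inert.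

Step 13
Reactants: 19 (3aS,4S,7aR)-4-hydroxy-4-(hydroxymethyl)-2,2-dimethyl-3a,7a-dihydro-1,3-benzodioxol-5(4H)-one; 20 benzoyl chloride
Product: 21 [(3aS,4S,7aR)-4-hydroxy-2,2-dimethyl-5-oxo-3a,4,5,7a-tetrahydro-1,3-benzodioxol-4-yl]methyl benzoate
Conditions: BzCl, pyridine, DMAP (cat.), CH2Cl2, 0 °C
Reagents that add atoms: none
Why: Acylation of the primary C7–OH, the tertiary C1–OH being unreactive under these conditions.

Step 14
Reactants: 21 [(3aS,4S,7aR)-4-hydroxy-2,2-dimethyl-5-oxo-3a,4,5,7a-tetrahydro-1,3-benzodioxol-4-yl]methyl benzoate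
Product: 22 [(1S,5R,6S)-1,5,6-trihydroxy-2-oxocyclohex-3-en-1-yl]methyl benzoate
Conditions: TFA–H2O (9:1), CH2Cl2, 0 °C
Reagents that add atoms: none
Why: Acid hydrolysis of the strained trans-fused acetonide, to which the benzoate and the enone are stable in the cold.

Step 15
Reactants: 22 [(1S,5R,6S)-1,5,6-trihydroxy-2-oxocyclohex-3-en-1-yl]methyl benzoate; 20 benzoyl chloride
Product: 23 zeylenone, [(1S,5R,6S)-5-(benzoyloxy)-1,6-dihydroxy-2-oxocyclohex-3-en-1-yl]methyl benzoate
Conditions: BzCl (1.05 equiv), pyridine, CH2Cl2, −30 → 0 °C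
Reagents that add atoms: none
Why: Kinetically selective acylation of the allylic C5–OH, which is flanked by the flat sp2 C4, over the C6–OH wedged beside the fully substituted C1 and over the tertiary C1–OH.

**Compound list**

1 | diethyl D-tartrate, diethyl (2S,3S)-2,3-dihydroxybutanedioate | CCOC(=O)[C@@H](O)[C@H](O)C(=O)OCC | starting material
2 | diethyl (4S,5S)-2,2-dimethyl-1,3-dioxolane-4,5-dicarboxylate | CCOC(=O)[C@H]1OC(C)(C)O[C@@H]1C(=O)OCC | intermediate
3 | (4S,5S)-5-(ethoxycarbonyl)-2,2-dimethyl-1,3-dioxolane-4-carboxylic acid | CCOC(=O)[C@H]1OC(C)(C)O[C@@H]1C(=O)O | intermediate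
4 | ethyl (4S,5R)-5-(hydroxymethyl)-2,2-dimethyl-1,3-dioxolane-4-carboxylate | CCOC(=O)[C@H]1OC(C)(C)O[C@@H]1CO | intermediate
5 | ethyl (4S,5S)-5-formyl-2,2-dimethyl-1,3-dioxolane-4-carboxylate | CCOC(=O)[C@H]1OC(C)(C)O[C@@H]1C=O | intermediate
6 | ethyl (4S,5R)-5-ethenyl-2,2-dimethyl-1,3-dioxolane-4-carboxylate | CCOC(=O)[C@H]1OC(C)(C)O[C@@H]1C=C | intermediate
7 | (4S,5R)-5-ethenyl-N-methoxy-N,2,2-trimethyl-1,3-dioxolane-4-carboxamide | CON(C)C(=O)[C@H]1OC(C)(C)O[C@@H]1C=C | intermediate
8 | 4-methoxybenzyl alcohol | COc1ccc(CO)cc1 | starting material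
9 | tributyl(iodomethyl)stannane | CCCC[Sn](CCCC)(CCCC)CI | starting material
10 | sodium 4-methoxybenzyl oxide | [Na+].[O-]Cc1ccc(OC)cc1 | intermediate (not isolated)
11 | tributyl{[(4-methoxybenzyl)oxy]methyl}stannane | CCCC[Sn](CCCC)(CCCC)COCc1ccc(OC)cc1 | intermediate
12 | [(4-methoxybenzyl)oxy]methyllithium | [Li]COCc1ccc(OC)cc1 | intermediate (not isolated)
13 | 1-[(4S,5R)-5-ethenyl-2,2-dimethyl-1,3-dioxolan-4-yl]-2-[(4-methoxybenzyl)oxy]ethan-1-one | COc1ccc(COCC(=O)[C@H]2OC(C)(C)O[C@@H]2C=C)cc1 | intermediate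
14 | methoxyallene (1-methoxypropa-1,2-diene) | COC=C=C | starting material
15 | 1-lithio-1-methoxyallene | [Li]C(OC)=C=C | intermediate (not isolated)
16 | (2S)-2-[(4S,5R)-5-ethenyl-2,2-dimethyl-1,3-dioxolan-4-yl]-3-methoxy-1-[(4-methoxybenzyl)oxy]penta-3,4-dien-2-ol | C=C=C(OC)[C@](O)(COCc1ccc(OC)cc1)[C@H]1OC(C)(C)O[C@@H]1C=C | intermediate
17 | (4S)-4-[(4S,5R)-5-ethenyl-2,2-dimethyl-1,3-dioxolan-4-yl]-4-hydroxy-5-[(4-methoxybenzyl)oxy]pent-1-en-3-one | C=CC(=O)[C@](O)(COCc1ccc(OC)cc1)[C@H]1OC(C)(C)O[C@@H]1C=C | intermediate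
18 | (3aS,4S,7aR)-4-hydroxy-4-{[(4-methoxybenzyl)oxy]methyl}-2,2-dimethyl-3a,7a-dihydro-1,3-benzodioxol-5(4H)-one | COc1ccc(COC[C@@]2(O)C(=O)C=C[C@H]3OC(C)(C)O[C@H]23)cc1 | intermediate
19 | (3aS,4S,7aR)-4-hydroxy-4-(hydroxymethyl)-2,2-dimethyl-3a,7a-dihydro-1,3-benzodioxol-5(4H)-one | OC[C@@]1(O)C(=O)C=C[C@H]2OC(C)(C)O[C@H]12 | intermediate
20 | benzoyl chloride | O=C(Cl)c1ccccc1 | starting material
21 | [(3aS,4S,7aR)-4-hydroxy-2,2-dimethyl-5-oxo-3a,4,5,7a-tetrahydro-1,3-benzodioxol-4-yl]methyl benzoate | O=C(OC[C@@]1(O)C(=O)C=C[C@H]2OC(C)(C)O[C@H]12)c1ccccc1 | intermediate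
22 | [(1S,5R,6S)-1,5,6-trihydroxy-2-oxocyclohex-3-en-1-yl]methyl benzoate | O=C(OC[C@@]1(O)C(=O)C=C[C@@H](O)[C@@H]1O)c1ccccc1 | intermediate
23 | zeylenone, [(1S,5R,6S)-5-(benzoyloxy)-1,6-dihydroxy-2-oxocyclohex-3-en-1-yl]methyl benzoate | O=C(OC[C@@]1(O)C(=O)C=C[C@@H](OC(=O)c2ccccc2)[C@@H]1O)c1ccccc1 | target

**Step count and risks**

Total step count: 15 (14 on the main line plus the one-step preparation of stannane 11).
Longest linear sequence: 14 steps (steps 1–6 and 8–15, from diethyl D-tartrate).

Steps most likely to fail: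

Step 11 (ring-closing metathesis). The C4 alkylidene may fail to engage the electron-poor vinyl ketone, or be held back by chelation to C1–OH and C2=O. Cross-metathesis through the C5 vinyl group and catalyst decay would then outpace closure of the strained trans-fused bicycle. The fallback closes the ring at the allylic alcohol oxidation level and sets out from 17. Luche reduction (NaBH4, CeCl3·7H2O, MeOH, −78 °C) should give the dienol F1 (17 with C2=O reduced to CHOH, both C2 epimers), a diene of two unhindered allylic carbinol/ether alkenes with an sp3 C2 that eases the ring strain. Grubbs II in CH2Cl2 should then close it to the cyclohexenediol F2 (18 with C2=O as CHOH). MnO2 in CH2Cl2 oxidises the secondary allylic alcohol and leaves the tertiary C1–OH, which comes back to the route at 18.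

Step 9 (addition of lithiated methoxyallene). Facial selectivity may be eroded if lithium bridges the carbonyl and the dioxolane oxygen, which directs attack to the opposite face and would give a mixture of C1 epimers. The fallback sets C1 by reagent control and sets out from ketone 13.
- Wittig methylenation (Ph3P=CH2, THF) gives the 1,1-disubstituted alkene F3.
- DDQ in wet CH2Cl2 frees the allylic alcohol F4.
- Sharpless asymmetric epoxidation (Ti(OiPr)4, L-(+)-diethyl tartrate, t-BuOOH, 4 Å MS, CH2Cl2, −20 °C) should epoxidise only the allylic-alcohol alkene, on the face the ligand dictates, to give the epoxy alcohol F5.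
- Sodium 4-methoxybenzyl oxide 10 in DMF at 60 °C opens the oxirane at its CH2 to give the diol F6; a Payne shift of the epoxide beforehand leads to the same stereoisomer. The new CH2OPMB carbon takes the place of C7 and the former C7 becomes C2.
- TEMPO/PhI(OAc)2 oxidises the primary alcohol to the α-hydroxy aldehyde F7.
- Vinylmagnesium bromide (excess, THF, −78 → 0 °C) gives the dienol F1 described above, and MnO2 (or Dess–Martin periodinane) oxidation of its secondary allylic alcohol comes back to the route at 17.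

Step 15 (final benzoylation). Site selectivity may be lost through acylation of C6–OH, double acylation or benzoyl migration between O5 and O6. The fallback masks the cis C1/C6 diol and sets out from triol 22. Phenylboronic acid (1.0 equiv, CH2Cl2, 4 Å MS, rt) should form the five-membered cyclic phenylboronate F8 across the cis C1–OH/C6–OH pair only, since the trans-diequatorial C5/C6 pair cannot be bridged in this way. Benzoylation of the one remaining hydroxyl (BzCl, pyridine, DMAP cat., 0 °C) gives the benzoylated boronate F9. Transesterification with pinacol in CH2Cl2 releases the diol and comes back to the route at 23.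

**Further compounds**

F1 | step 11 | dienol: 17 with C2=O reduced to CHOH (both C2 epimers) | C=CC(O)[C@](O)(COCc1ccc(OC)cc1)[C@H]1OC(C)(C)O[C@@H]1C=C
F2 | step 11 | cyclohexenediol: 18 with C2=O reduced to CHOH (both C2 epimers) | COc1ccc(COC[C@@]2(O)C(O)C=C[C@H]3OC(C)(C)O[C@H]23)cc1
F3 | step 9 | (4R,5R)-4-ethenyl-5-{3-[(4-methoxybenzyl)oxy]prop-1-en-2-yl}-2,2-dimethyl-1,3-dioxolane | C=C(COCc1ccc(OC)cc1)[C@H]1OC(C)(C)O[C@@H]1C=C
F4 | step 9 | 2-[(4R,5R)-5-ethenyl-2,2-dimethyl-1,3-dioxolan-4-yl]prop-2-en-1-ol | C=C(CO)[C@H]1OC(C)(C)O[C@@H]1C=C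
F5 | step 9 | {(2S)-2-[(4S,5R)-5-ethenyl-2,2-dimethyl-1,3-dioxolan-4-yl]oxiran-2-yl}methanol | OC[C@]1(CO1)[C@H]2OC(C)(C)O[C@@H]2C=C
F6 | step 9 | (2S)-2-[(4S,5R)-5-ethenyl-2,2-dimethyl-1,3-dioxolan-4-yl]-3-[(4-methoxybenzyl)oxy]propane-1,2-diol | OC[C@](O)(COCc1ccc(OC)cc1)[C@H]1OC(C)(C)O[C@@H]1C=C
F7 | step 9 | (2S)-2-[(4S,5R)-5-ethenyl-2,2-dimethyl-1,3-dioxolan-4-yl]-2-hydroxy-3-[(4-methoxybenzyl)oxy]propanal | O=C[C@](O)(COCc1ccc(OC)cc1)[C@H]1OC(C)(C)O[C@@H]1C=C
F8 | step 15 | cyclic phenylboronate of 22 across O1 and O6 (C5–OH free, C7–OBz) | O=C(OC[C@@]1(OB(O2)c3ccccc3)C(=O)C=C[C@@H](O)[C@@H]12)c1ccccc1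
F9 | step 15 | cyclic phenylboronate of zeylenone across O1 and O6 (C5–OBz, C7–OBz) | O=C(OC[C@@]1(OB(O2)c3ccccc3)C(=O)C=C[C@@H](OC(=O)c4ccccc4)[C@@H]12)c1ccccc1
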